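The data are simulated from invented constants; the scatter is artificial.

Should the charge be cleaned, taking [protic impurity] from the 0.600 mM of oak down to the 0.00800 mM of cedar, before a run of 2.0 min? That is the decision, and the examination starts from these flasks and runs:

the same everywhere: first end groups 10 mM

| flask | second end groups | protic impurity | remark | time |
|---|---|---|---|---|
| blue | 10 mM | 0.011 mM | run made earlier |  |
| violet | 10 mM | 0.70 mM | run made earlier |  |
| cedar | 10.0 mM | 0.00800 mM |  | 2.0 min |
| maple | 10.0 mM | 0.0200 mM |  | 2.0 min |
| larch | 10.0 mM | 0.0600 mM |  | 2.0 min |
| elm | 10.0 mM | 0.200 mM |  | 2.0 min |
| oak | 10.0 mM | 0.600 mM |  | 2.0 min |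

| run | time / s | links / % |
|---|---|---|
| blue | 10.0 | 43.8 |
| blue | 20.0 | 61.0 |
| blue | 30.0 | 69.3 |
| blue | 60.0 | 80.2 |
| blue | 120 | 87.3 |
| violet | 10.0 | 40.8 |
| violet | 20.0 | 58.0 |
| violet | 30.0 | 66.7 |
| violet | 60.0 | 76.2 |
| violet | 120 | 83.0 |

(standard deviation of a reading: 0.5 percentage points)

- what may be going on: first end groups + second end groups -> rings; second end groups + protic impurity -> quenched reagent; first end groups + second end groups -> links
- "hardly changes" means that all values lie within two and a half points (for a concentration: within two and a half percent of the largest)

- amount of links at the end, in percent of the first end groups charged for cedar, maple, larch, elm, oak, in this order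
- how that number moves from the first to the last of them (falls, then rises / hardly changes / rises, then falls / rises all the way / falls all the way)

Which reading matters? The last of each run, since the asked time is that of the last reading: there blue shows 87.3% links and violet 83.0%, and the two runs differ in nothing but [protic impurity].

What does the impurity cost, then? I call it the price of the impurity, meaning the mM of links missing at that time per mM of protic impurity charged. The gap of 4.3 percentage points on a charge of 10 mM, spread over the difference in impurity, gives a price, read from two scattered readings, of 0.624. Each mM quenched takes a mM of second end groups out of an equal charge and leaves them the limiting reagent, yet it costs less than a whole link, and blue still has 12.7% of its first end groups outside links at that time.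

But two runs draw a line through anything, so why trust it at oak? Oak lies inside the bracket, with less impurity than violet, and its impurity stays below the 1.27 mM of first end groups outside links in blue at that time, so I keep to the line.

What do you commit to? Counting from blue, I say 87.3% for cedar, 86.1% for elm and 83.6% for oak. That is a span of 3.7 points against the 2.5 points of "hardly changes", with 0.5 points of scatter on each reading behind it, so the row falls all the way, though not by a wide margin.

The forecast reads 87.3%, 87.2%, 87%, 86.3% and 83.9%, falls all the way, and says “The quench is therefore fast and simply unbalances the stoichiometry.” Its oak value stands above mine.

The flasks give 86.8%, 86.7%, 86.5%, 85.7% and 83.1%, falls all the way.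

    first end groups + second end groups → rings, rate k1*[first end groups] as long as [second end groups] is above zero (k = 0.00180 s⁻¹)
    second end groups + protic impurity → quenched reagent (k = 230 L mol⁻¹ s⁻¹)
    first end groups + second end groups → links (k = 8.20 L mol⁻¹ s⁻¹)

Oak at 2.00 min holds 11.2% of its first end groups and 5.24% of its second, each of its own charge, with [protic impurity] at 0%. Put to elm, the price gives a fall of 1.2 points below cedar, and elm stands 1.1 points below cedar.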